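## Structural features

1. The target is an unsymmetrical biflavanoid in which two 2-(4-hydroxyphenyl)chromane-3,4,7,8-tetrol units (rings A/C/B and A'/C'/B') are joined by one biaryl bond, C6–C6'.
2. The link is ortho to both 7-OH groups, so the centre is a 2,2'-biphenol with only two ortho substituents and no stable axis, and all chirality sits in the two pyran rings.
3. Each pyran ring carries three contiguous stereocentres, C2/C3/C4 being R,R,R (2,3-cis-3,4-cis, all three ring hydrogens on one face) and C2'/C3'/C4' being R,R,S (2,3-cis-3,4-trans), so that the target is the mono-C4'-epimer of a C2-symmetric dimer.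
4. Fragile groups: the C4 and C4' carbinols are benzylic, ortho to O1 and para to the 7-oxygen, and ionise to benzylic cations or para-quinone methides in acid or when the 7-OH is free; the pyrogallol-type A rings are oxidised by air in base; a 2,3-cis-dihydroflavonol stage can epimerise at C3.
5. The real difficulty is twofold: the 2,3-cis triads (chalcone-epoxide and dihydroflavonol chemistry delivers 2,3-trans), and a single stereochemical difference between two halves that are otherwise identical.
6. Feature used by the key step: H-2, H-3 and H-4 of ring C, and of ring C' before a late inversion at C4', lie on one face of each pyran ring, so each heterocycle is the syn-adduct of two H2 to one face of a planar 3-oxygenated chromen-4-one and a flat, achiral 6,6'-biflavonol already holds every carbon and oxygen atom of the target.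
7. Second feature: O7 and O7' are para to C4 and C4' and are the two oxygens of the biphenol, so one ether and one phenoxide there allow C4' alone to be inverted.
8. In one sentence: a flat, achiral 6,6'-biflavonol triacetate is hydrogenated on both chromenone rings at once by one chiral catalyst, which sets all six stereocentres as two all-cis triads.

## Logic of the disconnections

17 from 16: the five O–CH2Ph bonds are cut last. Benzyl ethers survive every earlier step and leave under neutral conditions. The forward step must spare the C4–O, C4'–O and O1–C2 bonds.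

16 from 14 (through 15): the C4'–O bond is exchanged with inversion and three acetyl–O bonds are cut. 16 differs from a pseudo-symmetric all-cis precursor at one centre only, so both triads can come from one operation. The demand is that only the half with the 7'-O-acetate ionises: its phenoxide gives 15, while the 7-O-benzyl half cannot form a quinone methide.

14 from 12 (through 13), the key disconnection: the six C–H bonds at C2, C3, C4, C2', C3' and C4' are removed. Six stereocentres fall to none and the precursor is flat and achiral. The forward step needs syn addition of H2 to one face of both rings with the same sense, carbonyl reduction anti to the axial 3-acetoxy group, and no epimerisation of 13.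

12 from 10 (through 11): three acyl–O bonds and one benzyl–O bond are cut. The desymmetrisation of the biphenol is placed on the robust flat compound, before any ionisable carbinol exists. The demand is mono-alkylation of one of two equivalent 7-OH groups in 10.

10 from 8 (through 9): the O1–C2 and C3–O bonds of both heterocycles and the two acetal O–C bonds are cut. Both chromenone rings come from open-chain enones in one oxidation. The demand is the flavonol (not aurone) pathway on both halves.

8 from 6 and 7: the two Cα=Cβ bonds are cut. The B rings arrive as a commercial aldehyde in one twofold condensation.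

6 from 4 and 5: the aryl–aryl bond (later C6–C6') is cut between two halves that differ only in the handle at that carbon, bromine in 4 and boron in 5. Both partners descend from the same bromide, so no second fragment synthesis is needed and the regiochemistry is fixed by the handles. The demand is a cross-coupling of two electron-rich, ortho-oxygenated arenes without loss of the boron group of 5.

5 from 4: the C–B bond is cut. Part of 4 is diverted to its boronate. The demand is borylation in the presence of the chelated phenol, the ketone and the acetal.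

4 from 1 (through 2 and 3): one C–Br and two O–C bonds are cut. The demands are regioselective etherification of the 4-OH, then the 3-OH, and bromination para to the free 2-OH.

## Other disconnections considered

Alternative 1: cut C6–C6' between two complete, differently configured monomers. The forward key step is a Suzuki–Miyaura coupling of the all-cis aryl bromide A1 with the 3,4-trans aryl pinacolboronate A2, then debenzylation. This is the plan that comes to mind first. It is not preferred because both triads must be built twice and separately in the 2,3-cis series, the coupling joins two electron-rich, ortho-oxygenated partners that each carry an ionisable C4 carbinol, and the step count roughly doubles.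

Alternative 2: cut O1–C2 and C3–O of both heterocycles at the dihydroflavonol level. The forward key step is a twofold Juliá–Colonna-type asymmetric epoxidation of the protected bis-chalcone A3 and 6-endo phenol opening to the bis-dihydroflavonol A4, then carbonyl reduction. Opening an (E)-chalcone epoxide at the benzylic carbon with inversion can only give the 2,3-trans relation (A4 is 2R,3R). Both C3 centres would then need inversion by oxidation and hydride return (LiBH(s-Bu)3) next to two epimerisable benzylic centres, which adds at least four twofold operations before the same end-game.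

Alternative 3: cut C3–C4 and C3'–C4' as a union of two carbonyl carbons of like polarity. The forward key step is a twofold SmI2 ketyl–aldehyde (pinacol) cyclisation of the tetra-aldehyde A5, closing both pyran rings as cis-3,4-diols. In such chelated cyclisations the new cis-diol is expected anti to the substituent on the neighbouring ring carbon, which is the 2,3-trans-3,4-cis relation and wrong at both C3. The α-aryloxy arylacetaldehyde centres of A5 are also configurationally labile, and the absolute configuration would still need a separate asymmetric etherification.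

Key step: step 11

Assumption: the sense of induction of the chiral ruthenium–carbene catalyst on a 3-acyloxyflavone cannot be read from precedent, so the ligand antipode that leads to the 2R series is to be assigned on monomeric 3-acetoxyflavone beforehand; it is written as (R,R) in step 11.

## Steps

Step 1
Reactants: 1 1-(2,3,4-trihydroxyphenyl)ethan-1-one (gallacetophenone)
Product: 2 1-[2,3-dihydroxy-4-(methoxymethoxy)phenyl]ethan-1-one
Conditions: MOMCl (1.05 equiv), K2CO3 (1.05 equiv), acetone, 0 °C
Reagents that add atoms: chloromethyl methyl ether, COCCl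
Why: Williamson-type O-alkylation; the 4-OH (para to the acetyl group, not hydrogen-bonded) is the most acidic hydroxyl, the 2-OH is locked in a hydrogen bond to the ketone and the 3-OH is flanked on both sides, so one equivalent of base and MOMCl should etherify O4 alone.

Step 2
Reactants: 2 1-[2,3-dihydroxy-4-(methoxymethoxy)phenyl]ethan-1-one
Product: 3 1-[3-(benzyloxy)-2-hydroxy-4-(methoxymethoxy)phenyl]ethan-1-one
Conditions: BnBr (1.1 equiv), K2CO3, DMF, 25 °C
Reagents that add atoms: benzyl bromide, BrCc1ccccc1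
Why: Williamson etherification of the only unchelated phenol; the 2-OH stays free because its hydrogen bond to the carbonyl group makes it the least reactive hydroxyl under carbonate conditions.

Step 3
Reactants: 3 1-[3-(benzyloxy)-2-hydroxy-4-(methoxymethoxy)phenyl]ethan-1-one
Product: 4 1-[3-(benzyloxy)-5-bromo-2-hydroxy-4-(methoxymethoxy)phenyl]ethan-1-one
Conditions: NBS (1.05 equiv), MeCN, 0 °C to 25 °C
Reagents that add atoms: N-bromosuccinimide, O=C1CCC(=O)N1Br
Why: Electrophilic aromatic bromination; C5 is para to the free 2-OH and ortho to the 4-alkoxy group, whereas C6 is meta to both and ortho to the acetyl group, so substitution should occur at C5 only. The batch of 4 is divided, about half for step 4 and the rest kept for step 5.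

Step 4
Reactants: 4 1-[3-(benzyloxy)-5-bromo-2-hydroxy-4-(methoxymethoxy)phenyl]ethan-1-one
Product: 5 1-[3-(benzyloxy)-2-hydroxy-4-(methoxymethoxy)-5-(4,4,5,5-tetramethyl-1,3,2-dioxaborolan-2-yl)phenyl]ethan-1-one
Conditions: B2pin2 (1.2 equiv), PdCl2(dppf) (3 mol %), KOAc (3 equiv), 1,4-dioxane, 90 °C
Reagents that add atoms: bis(pinacolato)diboron, CC1(C)OB(OC1(C)C)B1OC(C)(C)C(C)(C)O1
Why: Miyaura borylation of the aryl bromide; the weak acetate base disfavours onward Suzuki coupling, the chelated phenol, the ketone and the acetal are tolerated, and any biaryl formed by adventitious coupling is compound 6 itself and is not lost.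

Step 5
Reactants: 4 1-[3-(benzyloxy)-5-bromo-2-hydroxy-4-(methoxymethoxy)phenyl]ethan-1-one (1.0 equiv); 5 1-[3-(benzyloxy)-2-hydroxy-4-(methoxymethoxy)-5-(4,4,5,5-tetramethyl-1,3,2-dioxaborolan-2-yl)phenyl]ethan-1-one (1.05 equiv)
Product: 6 1,1'-[5,5'-bis(benzyloxy)-4,4'-dihydroxy-6,6'-bis(methoxymethoxy)-[1,1'-biphenyl]-3,3'-diyl]di(ethan-1-one)
Conditions: PdCl2(dppf) (5 mol %), K2CO3 (4 equiv), 1,4-dioxane/H2O (4:1, degassed), 85 °C
Reagents that add atoms: none
Why: Suzuki–Miyaura cross-coupling of the bromide with the boronate made from it; the two aryl groups are identical, so homocoupling of either partner also gives 6 and no cross-selectivity is needed, and only two ortho substituents flank the new bond.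

Step 6
Reactants: 6 1,1'-[5,5'-bis(benzyloxy)-4,4'-dihydroxy-6,6'-bis(methoxymethoxy)-[1,1'-biphenyl]-3,3'-diyl]di(ethan-1-one); 7 4-(benzyloxy)benzaldehyde (2.4 equiv)
Product: 8 (2E,2'E)-1,1'-[5,5'-bis(benzyloxy)-4,4'-dihydroxy-6,6'-bis(methoxymethoxy)-[1,1'-biphenyl]-3,3'-diyl]bis{3-[4-(benzyloxy)phenyl]prop-2-en-1-one}
Conditions: KOH, EtOH/THF, 25 °C
Reagents that add atoms: none
Why: Twofold Claisen–Schmidt condensation; the methyl ketone enolates add to the non-enolisable aldehyde and dehydrate to the conjugated (E)-enones, and the phenoxides, the acetals and the benzyl ethers are inert to hydroxide.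

Step 7
Reactants: 8 (2E,2'E)-1,1'-[5,5'-bis(benzyloxy)-4,4'-dihydroxy-6,6'-bis(methoxymethoxy)-[1,1'-biphenyl]-3,3'-diyl]bis{3-[4-(benzyloxy)phenyl]prop-2-en-1-one}
Product: 9 8,8'-bis(benzyloxy)-2,2'-bis[4-(benzyloxy)phenyl]-3,3'-dihydroxy-7,7'-bis(methoxymethoxy)-4H,4'H-[6,6'-bichromene]-4,4'-dione
Conditions: H2O2 (30% aq), NaOH (aq), MeOH/THF, 0 °C to 25 °C
Reagents that add atoms: hydrogen peroxide, OO
Why: Twofold Algar–Flynn–Oyamada reaction; alkaline hydrogen peroxide turns each 2'-hydroxychalcone unit into a 3-hydroxyflavone by oxidative cyclisation through O1–C2, and with no substituent at the position that becomes C5 the flavonol (not the aurone) pathway is expected.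

Step 8
Reactants: 9 8,8'-bis(benzyloxy)-2,2'-bis[4-(benzyloxy)phenyl]-3,3'-dihydroxy-7,7'-bis(methoxymethoxy)-4H,4'H-[6,6'-bichromene]-4,4'-dione
Product: 10 8,8'-bis(benzyloxy)-2,2'-bis[4-(benzyloxy)phenyl]-3,3',7,7'-tetrahydroxy-4H,4'H-[6,6'-bichromene]-4,4'-dione
Conditions: HCl (3 M aq), MeOH/THF, 50 °C
Reagents that add atoms: none
Why: Acid-catalysed acetal exchange removes both methoxymethyl groups; the flat flavonol core and the aryl benzyl ethers are stable to dilute HCl, and no stereocentre or ionisable benzylic carbinol is present yet.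

Step 9
Reactants: 10 8,8'-bis(benzyloxy)-2,2'-bis[4-(benzyloxy)phenyl]-3,3',7,7'-tetrahydroxy-4H,4'H-[6,6'-bichromene]-4,4'-dione
Product: 11 7,8,8'-tris(benzyloxy)-2,2'-bis[4-(benzyloxy)phenyl]-3,3',7'-trihydroxy-4H,4'H-[6,6'-bichromene]-4,4'-dione
Conditions: BnBr (1.0 equiv), K2CO3 (1.0 equiv), DMF, 0 °C to 25 °C
Reagents that add atoms: benzyl bromide, BrCc1ccccc1
Why: Williamson mono-alkylation; the 7-OH groups (vinylogous acids through the C4 carbonyl) are far more acidic than the chelated 3-OH groups, and they form a 2,2'-biphenol whose mono-anion is stabilised by an O–H···O− bond, so one equivalent of base and BnBr should give mainly the mono-ether, which cannot migrate later.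

Step 10
Reactants: 11 7,8,8'-tris(benzyloxy)-2,2'-bis[4-(benzyloxy)phenyl]-3,3',7'-trihydroxy-4H,4'H-[6,6'-bichromene]-4,4'-dione
Product: 12 7,8,8'-tris(benzyloxy)-2,2'-bis[4-(benzyloxy)phenyl]-4,4'-dioxo-4H,4'H-[6,6'-bichromene]-3,3',7'-triyl triacetate
Conditions: Ac2O, pyridine, DMAP (cat.), CH2Cl2, 25 °C
Reagents that add atoms: acetic anhydride, CC(=O)OC(C)=O
Why: Exhaustive O-acylation with nucleophilic catalysis caps the 7'-OH as an aryl acetate and turns both 3-OH groups into enol acetates, which blocks chelation of the hydrogenation catalyst by the 3-hydroxy-4-oxo unit and later supplies the leaving group at C4'.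

Step 11
Reactants: 12 7,8,8'-tris(benzyloxy)-2,2'-bis[4-(benzyloxy)phenyl]-4,4'-dioxo-4H,4'H-[6,6'-bichromene]-3,3',7'-triyl triacetate
Product: 14 (2R,2'R,3R,3'R,4R,4'R)-7,8,8'-tris(benzyloxy)-2,2'-bis[4-(benzyloxy)phenyl]-4,4'-dihydroxy-[6,6'-bichromane]-3,3',7'-triyl triacetate, via cis-dihydroflavonol triacetate 13 (not isolated)
Conditions: H2 (100 bar), Ru(cod)(2-methylallyl)2 (10 mol %), (R,R)-SINpEt·HBF4 [1,3-bis(1-(naphthalen-1-yl)ethyl)-4,5-dihydroimidazolium tetrafluoroborate] (20 mol %), KOtBu (20 mol %, catalyst preformed), toluene, 40 °C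
Reagents that add atoms: none
Why: Proposed new method: the hydride of a chiral ruthenium N-heterocyclic-carbene catalyst is expected to add H2 in syn fashion across the tetrasubstituted C2=C3 bond of each 3-acetoxychromen-4-one ring from the face selected by the ligand, which fixes C2 and C3 (and C2' and C3') together as the 2,3-cis pairs of 13, and then to reduce both C4 carbonyl groups. The closest known reaction types are the ruthenium–carbene hydrogenation of flavones and chromones to flavanones and flavanols (trisubstituted C2=C3, no 3-substituent) and the classical non-asymmetric heterogeneous hydrogenation of flavonols to 2,3-cis-3,4-cis-flavan-3,4-diols; new here is enantiofacial control at a 3-oxygenated, tetrasubstituted chromenone. No ring is closed. C2, C3, C2' and C3' are under catalyst control (one face, one syn addition per ring), whereas C4 and C4' are under substrate control: in 13 the 2-aryl group is equatorial and the 3-acetoxy group axial, so hydrogen should reach the carbonyl carbon anti to the axial C3–O bond (Felkin–Anh sense, as in hydride reductions of 2,3-cis-dihydroflavonols) and leave the 4-OH cis to the 3-OAc. The two rings are reduced independently, so occasional wrong-face events end in diastereomers that can be removed, and the enantiomeric purity of 14 should exceed the selectivity per ring (Horeau amplification). Selectivity needs are: no enolisation of 13 towards the 2,3-trans ketone, which a preformed catalyst without excess alkoxide, an aprotic solvent and fast carbonyl reduction should secure; no hydrogenolysis of the five benzyl ethers or of the C4–O bonds and no arene saturation, to which ruthenium is far less prone than palladium; and survival of the 7'-aryl acetate, which meets no nucleophile.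

Step 12
Reactants: 14 (2R,2'R,3R,3'R,4R,4'R)-7,8,8'-tris(benzyloxy)-2,2'-bis[4-(benzyloxy)phenyl]-4,4'-dihydroxy-[6,6'-bichromane]-3,3',7'-triyl triacetate
Product: 16 (2R,2'R,3R,3'R,4R,4'S)-7,8,8'-tris(benzyloxy)-2,2'-bis[4-(benzyloxy)phenyl]-[6,6'-bichromane]-3,3',4,4',7'-pentol, via para-quinone methide 15 (not isolated)
Conditions: K2CO3, THF/H2O (degassed), 25 °C then 40 °C
Reagents that add atoms: water, O
Why: The aryl acetate is cleaved first; acyl migration within the cis-3',4'-diol monoacetate brings an acetate onto O4', and the 7'-phenoxide expels it by 1,6-elimination to give 15 (known para-quinone methide generation from 4-hydroxybenzyl esters). Water then adds at C4' anti to the axial 3'-oxygen, the sense known for nucleophile capture at C4 of 2,3-cis-flavans, so C4' becomes S. In the other half the 7-O-benzyl ether cannot form a quinone methide, its acetate is saponified with acyl–oxygen cleavage and C4 stays R.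

Step 13
Reactants: 16 (2R,2'R,3R,3'R,4R,4'S)-7,8,8'-tris(benzyloxy)-2,2'-bis[4-(benzyloxy)phenyl]-[6,6'-bichromane]-3,3',4,4',7'-pentol
Product: 17 (2R,2'R,3R,3'R,4R,4'S)-2,2'-bis(4-hydroxyphenyl)-[6,6'-bichromane]-3,3',4,4',7,7',8,8'-octol (target)
Conditions: H2 (1 atm), Pd/C (10 wt %), THF/H2O, 25 °C, filtration under argon
Reagents that add atoms: none
Why: Hydrogenolysis of the five aryl benzyl ethers over palladium; phenolic benzyl ethers are cleaved much faster than secondary benzylic alcohols under neutral conditions (as in the debenzylation of 4-hydroxybenzyl-alcohol lignin models), and no acid or base is present that could ionise C4 or C4'.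

## Compound list

1 | 1-(2,3,4-trihydroxyphenyl)ethan-1-one (gallacetophenone) | CC(=O)c1ccc(O)c(O)c1O | starting material
2 | 1-[2,3-dihydroxy-4-(methoxymethoxy)phenyl]ethan-1-one | CC(=O)c1ccc(OCOC)c(O)c1O | intermediate
3 | 1-[3-(benzyloxy)-2-hydroxy-4-(methoxymethoxy)phenyl]ethan-1-one | CC(=O)c1ccc(OCOC)c(OCc2ccccc2)c1O | intermediate
4 | 1-[3-(benzyloxy)-5-bromo-2-hydroxy-4-(methoxymethoxy)phenyl]ethan-1-one | CC(=O)c1cc(Br)c(OCOC)c(OCc2ccccc2)c1O | intermediate
5 | 1-[3-(benzyloxy)-2-hydroxy-4-(methoxymethoxy)-5-(4,4,5,5-tetramethyl-1,3,2-dioxaborolan-2-yl)phenyl]ethan-1-one | CC(=O)c1cc(B2OC(C)(C)C(C)(C)O2)c(OCOC)c(OCc2ccccc2)c1O | intermediate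
6 | 1,1'-[5,5'-bis(benzyloxy)-4,4'-dihydroxy-6,6'-bis(methoxymethoxy)-[1,1'-biphenyl]-3,3'-diyl]di(ethan-1-one) | CC(=O)c1cc(-c2cc(C(C)=O)c(O)c(OCc3ccccc3)c2OCOC)c(OCOC)c(OCc2ccccc2)c1O | intermediate
7 | 4-(benzyloxy)benzaldehyde | O=Cc1ccc(OCc2ccccc2)cc1 | starting material
8 | (2E,2'E)-1,1'-[5,5'-bis(benzyloxy)-4,4'-dihydroxy-6,6'-bis(methoxymethoxy)-[1,1'-biphenyl]-3,3'-diyl]bis{3-[4-(benzyloxy)phenyl]prop-2-en-1-one} | O=C(/C=C/c1ccc(OCc2ccccc2)cc1)c1cc(-c2cc(C(=O)/C=C/c3ccc(OCc4ccccc4)cc3)c(O)c(OCc3ccccc3)c2OCOC)c(OCOC)c(OCc2ccccc2)c1O | intermediate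
9 | 8,8'-bis(benzyloxy)-2,2'-bis[4-(benzyloxy)phenyl]-3,3'-dihydroxy-7,7'-bis(methoxymethoxy)-4H,4'H-[6,6'-bichromene]-4,4'-dione | O=c1c(O)c(-c2ccc(OCc3ccccc3)cc2)oc2c(OCc3ccccc3)c(OCOC)c(-c3cc4c(=O)c(O)c(-c5ccc(OCc6ccccc6)cc5)oc4c(OCc4ccccc4)c3OCOC)cc12 | intermediate
10 | 8,8'-bis(benzyloxy)-2,2'-bis[4-(benzyloxy)phenyl]-3,3',7,7'-tetrahydroxy-4H,4'H-[6,6'-bichromene]-4,4'-dione | O=c1c(O)c(-c2ccc(OCc3ccccc3)cc2)oc2c(OCc3ccccc3)c(O)c(-c3cc4c(=O)c(O)c(-c5ccc(OCc6ccccc6)cc5)oc4c(OCc4ccccc4)c3O)cc12 | intermediate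
11 | 7,8,8'-tris(benzyloxy)-2,2'-bis[4-(benzyloxy)phenyl]-3,3',7'-trihydroxy-4H,4'H-[6,6'-bichromene]-4,4'-dione | O=c1c(O)c(-c2ccc(OCc3ccccc3)cc2)oc2c(OCc3ccccc3)c(OCc3ccccc3)c(-c3cc4c(=O)c(O)c(-c5ccc(OCc6ccccc6)cc5)oc4c(OCc4ccccc4)c3O)cc12 | intermediate
12 | 7,8,8'-tris(benzyloxy)-2,2'-bis[4-(benzyloxy)phenyl]-4,4'-dioxo-4H,4'H-[6,6'-bichromene]-3,3',7'-triyl triacetate | O=c1c(OC(C)=O)c(-c2ccc(OCc3ccccc3)cc2)oc2c(OCc3ccccc3)c(OCc3ccccc3)c(-c3cc4c(=O)c(OC(C)=O)c(-c5ccc(OCc6ccccc6)cc5)oc4c(OCc4ccccc4)c3OC(C)=O)cc12 | intermediate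
13 | (2R,2'R,3S,3'S)-7,8,8'-tris(benzyloxy)-2,2'-bis[4-(benzyloxy)phenyl]-4,4'-dioxo-[6,6'-bichromane]-3,3',7'-triyl triacetate | O=C1[C@@H](OC(C)=O)[C@@H](c2ccc(OCc3ccccc3)cc2)Oc2c(OCc3ccccc3)c(OCc3ccccc3)c(-c3cc4C(=O)[C@@H](OC(C)=O)[C@@H](c5ccc(OCc6ccccc6)cc5)Oc4c(OCc4ccccc4)c3OC(C)=O)cc12 | intermediate (not isolated)
14 | (2R,2'R,3R,3'R,4R,4'R)-7,8,8'-tris(benzyloxy)-2,2'-bis[4-(benzyloxy)phenyl]-4,4'-dihydroxy-[6,6'-bichromane]-3,3',7'-triyl triacetate | O[C@H]1[C@@H](OC(C)=O)[C@@H](c2ccc(OCc3ccccc3)cc2)Oc2c(OCc3ccccc3)c(OCc3ccccc3)c(-c3cc4[C@@H](O)[C@@H](OC(C)=O)[C@@H](c5ccc(OCc6ccccc6)cc5)Oc4c(OCc4ccccc4)c3OC(C)=O)cc12 | intermediate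
15 | (2R,3R,4R)-7,8-bis(benzyloxy)-2-[4-(benzyloxy)phenyl]-6-{(2R,3R)-8-(benzyloxy)-2-[4-(benzyloxy)phenyl]-3-hydroxy-7-oxo-2,3-dihydro-7H-chromen-6-yl}-4-hydroxychroman-3-yl acetate | O[C@H]1[C@@H](OC(C)=O)[C@@H](c2ccc(OCc3ccccc3)cc2)Oc2c(OCc3ccccc3)c(OCc3ccccc3)c(C3=CC4=C[C@@H](O)[C@@H](c5ccc(OCc6ccccc6)cc5)OC4=C(OCc4ccccc4)C3=O)cc12 | intermediate (not isolated)
16 | (2R,2'R,3R,3'R,4R,4'S)-7,8,8'-tris(benzyloxy)-2,2'-bis[4-(benzyloxy)phenyl]-[6,6'-bichromane]-3,3',4,4',7'-pentol | O[C@H]1[C@@H](O)[C@@H](c2ccc(OCc3ccccc3)cc2)Oc2c(OCc3ccccc3)c(OCc3ccccc3)c(-c3cc4[C@H](O)[C@@H](O)[C@@H](c5ccc(OCc6ccccc6)cc5)Oc4c(OCc4ccccc4)c3O)cc12 | intermediate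
17 | (2R,2'R,3R,3'R,4R,4'S)-2,2'-bis(4-hydroxyphenyl)-[6,6'-bichromane]-3,3',4,4',7,7',8,8'-octol | O[C@H]1[C@@H](O)[C@@H](c2ccc(O)cc2)Oc2c(O)c(O)c(-c3cc4[C@H](O)[C@@H](O)[C@@H](c5ccc(O)cc5)Oc4c(O)c3O)cc12 | target

## Step count and least certain steps

Total step count: 13. Longest linear sequence: 13 steps (1 to 17; 7 is commercial, and 5 is made from part of 4 and coupled with the rest).

Step 11 (key step, proposed new method). What may go wrong: insufficient enantiofacial discrimination or no turnover at the tetrasubstituted, acyloxy-bearing C2=C3 bond; enolisation of the intermediate ketone with loss of the 2,3-cis relation; partial loss of benzyl groups. Fallback with known chemistry, from 12 back to 14: hydrogenation of 12 over PtO2 in EtOAc, which follows the classical non-asymmetric all-cis hydrogenation of flavonol derivatives and has no facial preference between the halves. It should give 14 together with its enantiomer, the (2S,2'S,3S,3'S,4S,4'S)-triacetate F1, and the hetero-chiral pair (mutual enantiomers, diastereomers of 14), the (2R,2'S,3R,3'S,4R,4'S)-triacetate F2 and the (2S,2'R,3S,3'R,4S,4'R)-triacetate F3. F2 and F3 are removed on silica, and 14 is separated from F1 by preparative chromatography on a cellulose tris(3,5-dimethylphenylcarbamate) phase. The route is rejoined at 14, with at most a quarter of the material ending there.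

Step 12. What may go wrong: saponification of the 3'/4'-acetate outruns the 1,6-elimination, so the 7'-phenoxide half ionises only slowly through hydroxide loss, or reversible ionisation stops at a mixture of C4' epimers. Fallback, from 14 to 17: ionise the other half by acid instead of this half by base; after deprotection the two halves are constitutionally identical, so inverting C4 instead of C4' gives the same target. Cold saponification of 14 (K2CO3, MeOH/H2O, 0 °C) should give the all-cis (2R,2'R,3R,3'R,4R,4'R)-pentol F4. Phenol-selective acylation (CbzCl, K2CO3, acetone, 0 °C) should give the 7'-O-benzyloxycarbonyl derivative F5. Mild acid (PPTS, THF/H2O, 40 °C) should then ionise only the 7-O-benzyl half, since a para-alkoxy group stabilises the benzylic cation far better than a para-carbonate, and water enters anti to the 3-OH to give the C4-inverted carbonate F6. Hydrogenolysis of F6 under the conditions of step 13 removes the five benzyl ethers and the benzyl carbonate and rejoins the route at 17.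

Step 9. What may go wrong: over-alkylation to the 7,7'-dibenzyl ether and a statistical mixture if the biphenol mono-anion effect is weak. Fallback, from 10 to 11: enforce mono-benzylation by structure. 10 with benzaldehyde dimethyl acetal and camphorsulfonic acid (toluene, 80 °C) should give the cyclic benzylidene acetal across O7 and O7', F7. Ionic hydrogenation of F7 (Et3SiH, CF3CO2H, CH2Cl2, 0 °C) opens the acetal to one benzyl ether and one free phenol, which is 11.

Step 13. What may go wrong: hydrogenolytic loss of the C4 or C4' hydroxyl, or scrambling of the all-cis C4 through a quinone methide once the 7-OH is free on the catalyst surface. Fallback, from 16 to 17: mask the carbinols before debenzylation. Silylation of 16 (Et3SiOTf, 2,6-lutidine, CH2Cl2, −78 °C) should give the 3,3',4,4',7'-penta-O-triethylsilyl ether F8. Hydrogenolysis (H2, Pd/C, EtOAc) gives the debenzylated penta-O-triethylsilyl ether F9, in which the benzylic oxygens bear poor leaving groups. Buffered desilylation (HF·pyridine, pyridine, THF, 0 °C) rejoins the route at 17.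

## Further compounds

F1 | step 11 | (2S,2'S,3S,3'S,4S,4'S)-7,8,8'-tris(benzyloxy)-2,2'-bis[4-(benzyloxy)phenyl]-4,4'-dihydroxy-[6,6'-bichromane]-3,3',7'-triyl triacetate (enantiomer of 14) | O[C@@H]1[C@H](OC(C)=O)[C@H](c2ccc(OCc3ccccc3)cc2)Oc2c(OCc3ccccc3)c(OCc3ccccc3)c(-c3cc4[C@H](O)[C@H](OC(C)=O)[C@H](c5ccc(OCc6ccccc6)cc5)Oc4c(OCc4ccccc4)c3OC(C)=O)cc12
F2 | step 11 | (2R,2'S,3R,3'S,4R,4'S)-7,8,8'-tris(benzyloxy)-2,2'-bis[4-(benzyloxy)phenyl]-4,4'-dihydroxy-[6,6'-bichromane]-3,3',7'-triyl triacetate | O[C@H]1[C@@H](OC(C)=O)[C@@H](c2ccc(OCc3ccccc3)cc2)Oc2c(OCc3ccccc3)c(OCc3ccccc3)c(-c3cc4[C@H](O)[C@H](OC(C)=O)[C@H](c5ccc(OCc6ccccc6)cc5)Oc4c(OCc4ccccc4)c3OC(C)=O)cc12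
F3 | step 11 | (2S,2'R,3S,3'R,4S,4'R)-7,8,8'-tris(benzyloxy)-2,2'-bis[4-(benzyloxy)phenyl]-4,4'-dihydroxy-[6,6'-bichromane]-3,3',7'-triyl triacetate | O[C@@H]1[C@H](OC(C)=O)[C@H](c2ccc(OCc3ccccc3)cc2)Oc2c(OCc3ccccc3)c(OCc3ccccc3)c(-c3cc4[C@@H](O)[C@@H](OC(C)=O)[C@@H](c5ccc(OCc6ccccc6)cc5)Oc4c(OCc4ccccc4)c3OC(C)=O)cc12
F4 | step 12 | (2R,2'R,3R,3'R,4R,4'R)-7,8,8'-tris(benzyloxy)-2,2'-bis[4-(benzyloxy)phenyl]-[6,6'-bichromane]-3,3',4,4',7'-pentol | O[C@H]1[C@@H](O)[C@@H](c2ccc(OCc3ccccc3)cc2)Oc2c(OCc3ccccc3)c(OCc3ccccc3)c(-c3cc4[C@@H](O)[C@@H](O)[C@@H](c5ccc(OCc6ccccc6)cc5)Oc4c(OCc4ccccc4)c3O)cc12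
F5 | step 12 | benzyl (2R,3R,4R)-8-(benzyloxy)-2-[4-(benzyloxy)phenyl]-6-{(2R,3R,4R)-7,8-bis(benzyloxy)-2-[4-(benzyloxy)phenyl]-3,4-dihydroxychroman-6-yl}-3,4-dihydroxychroman-7-yl carbonate | O[C@H]1[C@@H](O)[C@@H](c2ccc(OCc3ccccc3)cc2)Oc2c(OCc3ccccc3)c(OCc3ccccc3)c(-c3cc4[C@@H](O)[C@@H](O)[C@@H](c5ccc(OCc6ccccc6)cc5)Oc4c(OCc4ccccc4)c3OC(=O)OCc3ccccc3)cc12
F6 | step 12 | benzyl (2R,3R,4R)-8-(benzyloxy)-2-[4-(benzyloxy)phenyl]-6-{(2R,3R,4S)-7,8-bis(benzyloxy)-2-[4-(benzyloxy)phenyl]-3,4-dihydroxychroman-6-yl}-3,4-dihydroxychroman-7-yl carbonate | O[C@@H]1[C@@H](O)[C@@H](c2ccc(OCc3ccccc3)cc2)Oc2c(OCc3ccccc3)c(OCc3ccccc3)c(-c3cc4[C@@H](O)[C@@H](O)[C@@H](c5ccc(OCc6ccccc6)cc5)Oc4c(OCc4ccccc4)c3OC(=O)OCc3ccccc3)cc12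
F7 | step 9 | cyclic benzylidene acetal of 10 across O7 and O7' (6-phenyldibenzo[d,f][1,3]dioxepine core fused to both 8-(benzyloxy)-2-[4-(benzyloxy)phenyl]-3-hydroxychromen-4-one units) | O=c1c(O)c(-c2ccc(OCc3ccccc3)cc2)oc2c(OCc3ccccc3)c3OC(c4ccccc4)Oc4c(OCc5ccccc5)c5oc(-c6ccc(OCc7ccccc7)cc6)c(O)c(=O)c5cc4-c3cc12
F8 | step 13 | 3,3',4,4',7'-penta-O-triethylsilyl ether of 16 (configuration as in 16) | CC[Si](CC)(CC)O[C@H]1[C@@H](O[Si](CC)(CC)CC)[C@@H](c2ccc(OCc3ccccc3)cc2)Oc2c(OCc3ccccc3)c(OCc3ccccc3)c(-c3cc4[C@H](O[Si](CC)(CC)CC)[C@@H](O[Si](CC)(CC)CC)[C@@H](c5ccc(OCc6ccccc6)cc5)Oc4c(OCc4ccccc4)c3O[Si](CC)(CC)CC)cc12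
F9 | step 13 | 3,3',4,4',7'-penta-O-triethylsilyl ether of 17 (configuration as in 17; silyl groups on the 3,4-trans half at O3', O4', O7' and on the all-cis half at O3, O4) | CC[Si](CC)(CC)O[C@H]1[C@@H](O[Si](CC)(CC)CC)[C@@H](c2ccc(O)cc2)Oc2c(O)c(O)c(-c3cc4[C@H](O[Si](CC)(CC)CC)[C@@H](O[Si](CC)(CC)CC)[C@@H](c5ccc(O)cc5)Oc4c(O)c3O[Si](CC)(CC)CC)cc12
A1 | alternative 1 | (2R,3R,4R)-7,8-bis(benzyloxy)-2-[4-(benzyloxy)phenyl]-6-bromochromane-3,4-diol | O[C@H]1[C@@H](O)[C@@H](c2ccc(OCc3ccccc3)cc2)Oc2c(OCc3ccccc3)c(OCc3ccccc3)c(Br)cc12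
A2 | alternative 1 | (2R,3R,4S)-7,8-bis(benzyloxy)-2-[4-(benzyloxy)phenyl]-6-(4,4,5,5-tetramethyl-1,3,2-dioxaborolan-2-yl)chromane-3,4-diol | O[C@@H]1[C@@H](O)[C@@H](c2ccc(OCc3ccccc3)cc2)Oc2c(OCc3ccccc3)c(OCc3ccccc3)c(B3OC(C)(C)C(C)(C)O3)cc12
A3 | alternative 2 | (2E,2'E)-1,1'-[5,5',6,6'-tetrakis(benzyloxy)-4,4'-bis(methoxymethoxy)-[1,1'-biphenyl]-3,3'-diyl]bis{3-[4-(benzyloxy)phenyl]prop-2-en-1-one} | COCOc1c(C(=O)/C=C/c2ccc(OCc3ccccc3)cc2)cc(-c2cc(C(=O)/C=C/c3ccc(OCc4ccccc4)cc3)c(OCOC)c(OCc3ccccc3)c2OCc2ccccc2)c(OCc2ccccc2)c1OCc1ccccc1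
A4 | alternative 2 | (2R,2'R,3R,3'R)-7,7',8,8'-tetrakis(benzyloxy)-2,2'-bis[4-(benzyloxy)phenyl]-3,3'-dihydroxy-[6,6'-bichromane]-4,4'-dione | O=C1[C@H](O)[C@@H](c2ccc(OCc3ccccc3)cc2)Oc2c(OCc3ccccc3)c(OCc3ccccc3)c(-c3cc4C(=O)[C@H](O)[C@@H](c5ccc(OCc6ccccc6)cc5)Oc4c(OCc4ccccc4)c3OCc3ccccc3)cc12
A5 | alternative 3 | 4,4'-bis{(1R)-1-[4-(benzyloxy)phenyl]-2-oxoethoxy}-5,5',6,6'-tetrakis(benzyloxy)-[1,1'-biphenyl]-3,3'-dicarbaldehyde | O=Cc1cc(-c2cc(C=O)c(O[C@@H](C=O)c3ccc(OCc4ccccc4)cc3)c(OCc3ccccc3)c2OCc2ccccc2)c(OCc2ccccc2)c(OCc2ccccc2)c1O[C@@H](C=O)c1ccc(OCc2ccccc2)cc1
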